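**Plan**
- Retrosynthetic cuts, in order: the C1 ester and the O–arylethyl bond at C9 (both protecting groups); C12–C13 (conjugate addition to oct-1-en-3-one); excision of C12, i.e. C8–C12 and C11–C12 (reverse of a one-carbon ring expansion); C8–C11 and C9–C10 of the resulting cyclobutanone (ketene plus enol ether); C7–C8 (acetylide alkylation); C5=C6 (Wittig).
- Enabling feature: in the cyclopentane C8–C9–C10–C11–C12 the cis pair C8 (carbon chain) and C9 (oxygen) sits next to the C10 methylene and the C11 carbonyl. The four atoms C8–C9–C10–C11 are therefore a hidden cis-2-alkyl-3-alkoxycyclobutanone, available from a Z-enol ether C8=C9 and the ketene C10=C11=O, with C12 inserted afterwards.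
- Forward order: the C1–C7 bromide is made by Wittig reaction; the alkynyl ether of the chiral alcohol is alkylated with it and semihydrogenated to the Z,Z-dienyl ether; dichloroketene closes the four-membered ring; CH2N2 expands it to the five-membered ring; the C13–C20 chain is added at C12 by Mukaiyama–Michael reaction; dechlorination, ether cleavage and enzymatic ester hydrolysis finish the route.
- Stereochemistry: C5=C6 (Z) comes from the Wittig step; the cis C8/C9 relation comes from the Z enol ether and suprafacial cycloaddition; the absolute sense comes from the (R)-1-(2,4,6-triisopropylphenyl)ethyl group on oxygen; C12 is set trans to C8 by attack anti to the neighbouring side chain.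

Key step: step 7

Assumption: the facial sense of the cycloaddition is taken from the conformational model described under step 7, which calls for the (R)-alcohol; should the sense prove opposite, the (S)-alcohol would be used with no other change.

Step 1
Reactants: 1 (4-carboxybutyl)triphenylphosphonium bromide; 2 (tert-butyldimethylsilyloxy)acetaldehyde
Product: 4 (Z)-7-(tert-butyldimethylsilyloxy)hept-5-enoic acid, via phosphorus ylide 3 (not isolated)
Conditions: NaN(SiMe3)2 (2.1 equiv), THF, 0 °C; then 2, −78 °C → rt; 1 M HCl to pH 4 at 0 °C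
Reagents that add atoms: none
Why: Wittig olefination of an aldehyde with a non-stabilised ylide runs under kinetic control through the cis-oxaphosphetane and should give the Z alkene C5=C6, the carboxyl group travelling as its sodium salt.

Step 2
Reactants: 4 (Z)-7-(tert-butyldimethylsilyloxy)hept-5-enoic acid
Product: 5 methyl (Z)-7-(tert-butyldimethylsilyloxy)hept-5-enoate
Conditions: MeI, K2CO3, DMF, rt
Reagents that add atoms: iodomethane, CI
Why: SN2 O-alkylation of the potassium carboxylate is a mild esterification that leaves the allylic silyl ether and the Z alkene untouched.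

Step 3
Reactants: 5 methyl (Z)-7-(tert-butyldimethylsilyloxy)hept-5-enoate
Product: 6 methyl (Z)-7-bromohept-5-enoate
Conditions: Ph3PBr2, CH2Cl2, 0 °C → rt
Reagents that add atoms: dibromotriphenylphosphorane, BrP(Br)(c1ccccc1)(c1ccccc1)c1ccccc1
Why: Ph3PBr2 converts silyl ethers directly into bromides (Appel-type activation of oxygen as an oxyphosphonium ion, then SN2 attack of bromide at the primary allylic carbon), which at low temperature should preserve the Z geometry.

Step 4
Reactants: 7 (R)-1-(2,4,6-triisopropylphenyl)ethanol; 8 trichloroethylene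
Product: 11 2-[(R)-1-{[(E)-1,2-dichloroethenyl]oxy}ethyl]-1,3,5-triisopropylbenzene, via potassium alkoxide 9 (not isolated), via dichloroacetylene 10 (not isolated)
Conditions: KH, THF, 0 °C → rt; then 8, −50 °C → rt; MeOH quench
Reagents that add atoms: none
Why: Base-induced loss of HCl from trichloroethylene gives dichloroacetylene, to which the alkoxide adds in anti fashion (elimination–addition) to give the (E)-1,2-dichlorovinyl ether after protonation, without touching the carbinol centre.

Step 5
Reactants: 11 2-[(R)-1-{[(E)-1,2-dichloroethenyl]oxy}ethyl]-1,3,5-triisopropylbenzene; 6 methyl (Z)-7-bromohept-5-enoate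
Product: 14 methyl (Z)-9-[(R)-1-(2,4,6-triisopropylphenyl)ethoxy]non-5-en-8-ynoate, via chloroalkynyl ether 12 (not isolated), via lithium alkoxyacetylide 13 (not isolated)
Conditions: n-BuLi (2.0 equiv), THF, −78 → −40 °C; then 6, HMPA, −78 → −20 °C
Reagents that add atoms: none
Why: Lithiation at the CHCl carbon and loss of LiCl give the chloroalkyne, Cl/Li exchange with the second equivalent of n-BuLi gives the lithium alkoxyacetylide, and its SN2 alkylation at the primary allylic bromide (acetylide alkylation) should, in THF/HMPA at low temperature, outpace addition to the methyl ester.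

Step 6
Reactants: 14 methyl (Z)-9-[(R)-1-(2,4,6-triisopropylphenyl)ethoxy]non-5-en-8-ynoate
Product: 15 methyl (5Z,8Z)-9-[(R)-1-(2,4,6-triisopropylphenyl)ethoxy]nona-5,8-dienoate
Conditions: H2 (1 atm), 5% Pd/BaSO4, pyridine, rt, stopped after uptake of 1 equiv
Reagents that add atoms: none
Why: Semihydrogenation of the electron-rich alkynyl ether over a poisoned palladium catalyst delivers both hydrogens to one face from the metal surface and should give the Z enol ether C8=C9, the disubstituted C5=C6 alkene being reduced far more slowly.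

Step 7
Reactants: 15 methyl (5Z,8Z)-9-[(R)-1-(2,4,6-triisopropylphenyl)ethoxy]nona-5,8-dienoate; 16 trichloroacetyl chloride
Product: 18 methyl (Z)-7-[(1S,2R)-3,3-dichloro-4-oxo-2-{(R)-1-(2,4,6-triisopropylphenyl)ethoxy}cyclobutyl]hept-5-enoate (ring substituents cis), via dichloroketene 17 (not isolated)
Conditions: Zn–Cu couple, 16 added slowly, Et2O, 0 °C → rt; filtered, washed with cold aq. NaHCO3, used without chromatography
Reagents that add atoms: none
Why: Dichloroketene, released from 16 by reductive 1,2-dechlorination with zinc, undergoes a concerted but asynchronous ketene–alkene (2+2) cycloaddition with the enol ether, the closest known reaction type being the addition of dichloroketene to Z-enol ethers of chiral 1-arylethanols. The electron-rich carbon C8 bonds to the electrophilic ketene carbonyl carbon C11 and the CCl2 carbon C10 to the oxygen-bearing C9, so the four-membered ring C8–C9–C10–C11 closes in a single intermolecular step by formation of two σ-bonds. The addition is suprafacial on the enol ether, so its Z geometry is carried over into the cis relation of the C8 side chain and the C9 oxygen. The absolute configuration at C8 and C9 is controlled by the auxiliary: in the s-trans enol ether with the carbinol C–H lying in the plane of the double bond, the triisopropylphenyl group covers one π-face and the ketene should enter from the face of the small methyl group. The step needs π-facial selectivity (auxiliary), regioselectivity (fixed by the polarisation of the enol ether) and chemoselectivity for C8=C9 over the isolated C5=C6 alkene and the ester, which the far higher nucleophilicity of the enol ether and the slow addition of 16 should secure.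

Step 8
Reactants: 18 methyl (Z)-7-[(1S,2R)-3,3-dichloro-4-oxo-2-{(R)-1-(2,4,6-triisopropylphenyl)ethoxy}cyclobutyl]hept-5-enoate
Product: 19 methyl (Z)-7-[(1R,2R)-3,3-dichloro-4-oxo-2-{(R)-1-(2,4,6-triisopropylphenyl)ethoxy}cyclopentyl]hept-5-enoate
Conditions: CH2N2, Et2O (trace MeOH), 0 °C → rt; AcOH quench
Reagents that add atoms: diazomethane, C=[N+]=[N-]
Why: Diazomethane adds to the strained, chlorine-activated carbonyl and the non-chlorinated, more electron-rich carbon C8 migrates with retention as N2 leaves (Büchner–Curtius–Schlotterbeck homologation), placing the new CH2 (C12) between C11 and C8, while the less strained cyclopentanone product reacts much more slowly.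

Step 9
Reactants: 19 methyl (Z)-7-[(1R,2R)-3,3-dichloro-4-oxo-2-{(R)-1-(2,4,6-triisopropylphenyl)ethoxy}cyclopentyl]hept-5-enoate
Product: 20 methyl (Z)-7-[(1R,5R)-4,4-dichloro-5-{(R)-1-(2,4,6-triisopropylphenyl)ethoxy}-3-(trimethylsilyloxy)cyclopent-2-en-1-yl]hept-5-enoate
Conditions: Me3SiOTf, Et3N, CH2Cl2, −20 → 0 °C; pentane extraction, used crude
Reagents that add atoms: trimethylsilyl trifluoromethanesulfonate, C[Si](C)(C)OS(=O)(=O)C(F)(F)F
Why: Soft enolisation can only go towards C12 because C10 carries no hydrogen, so a single silyl enol ether (C11=C12) is expected and no free enolate capable of Favorskii-type chemistry is formed.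

Step 10
Reactants: 20 methyl (Z)-7-[(1R,5R)-4,4-dichloro-5-{(R)-1-(2,4,6-triisopropylphenyl)ethoxy}-3-(trimethylsilyloxy)cyclopent-2-en-1-yl]hept-5-enoate; 21 oct-1-en-3-one
Product: 22 methyl (Z)-7-[(1R,2R,5R)-4,4-dichloro-3-oxo-2-(3-oxooctyl)-5-{(R)-1-(2,4,6-triisopropylphenyl)ethoxy}cyclopentyl]hept-5-enoate
Conditions: BF3·OEt2, i-PrOH, CH2Cl2, −78 °C
Reagents that add atoms: none
Why: In this Mukaiyama–Michael addition the BF3-activated enone is attacked at its terminal carbon by C12 on the ring face opposite the adjacent C8 side chain and the C9 alkoxy group, which sets C12 trans to C8, while the alcohol takes up the silyl group and protonates the new enolate so that the 1,5-diketone is released before the enone can polymerise.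

Step 11
Reactants: 22 methyl (Z)-7-[(1R,2R,5R)-4,4-dichloro-3-oxo-2-(3-oxooctyl)-5-{(R)-1-(2,4,6-triisopropylphenyl)ethoxy}cyclopentyl]hept-5-enoate
Product: 24 methyl (Z)-7-[(1R,2R,5S)-3-oxo-2-(3-oxooctyl)-5-{(R)-1-(2,4,6-triisopropylphenyl)ethoxy}cyclopentyl]hept-5-enoate, via monochloro ketone 23 (not isolated)
Conditions: Bu3SnH (2.5 equiv), AIBN (cat.), benzene, 80 °C
Reagents that add atoms: none
Why: In this radical chain dehalogenation the stannyl radical abstracts each activated α-chlorine in turn and the α-keto radical takes hydrogen from Bu3SnH faster than it can cyclise onto the remote alkene or expel the β-alkoxy group, so the C9–O bond and all stereocentres should survive under neutral conditions.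

Step 12
Reactants: 24 methyl (Z)-7-[(1R,2R,5S)-3-oxo-2-(3-oxooctyl)-5-{(R)-1-(2,4,6-triisopropylphenyl)ethoxy}cyclopentyl]hept-5-enoate
Product: 25 methyl (Z)-7-[(1R,2R,5S)-5-hydroxy-3-oxo-2-(3-oxooctyl)cyclopentyl]hept-5-enoate
Conditions: CF3CO2H, CH2Cl2, 0 °C, short contact; cold aq. NaHCO3
Reagents that add atoms: none
Why: Acidolysis of the 1-arylethyl ether proceeds by protonation and SN1/E1 ionisation to the stabilised benzylic cation, which loses a proton to the styrene, so the C9 hydroxyl is freed with its configuration intact because the C9–O bond is not broken.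

Step 13
Reactants: 25 methyl (Z)-7-[(1R,2R,5S)-5-hydroxy-3-oxo-2-(3-oxooctyl)cyclopentyl]hept-5-enoate
Product: 26 (Z)-7-[(1R,2R,5S)-5-hydroxy-3-oxo-2-(3-oxooctyl)cyclopentyl]hept-5-enoic acid (13,14-dihydro-15-keto-PGD2)
Conditions: pig liver esterase, pH 7 phosphate buffer/acetone, rt
Reagents that add atoms: water, O
Why: Enzymatic ester hydrolysis at neutral pH cleaves the unhindered methyl ester without the base that would dehydrate the β-hydroxy ketone or epimerise C12.

**Compound list**
1 | (4-carboxybutyl)triphenylphosphonium bromide | OC(=O)CCCC[P+](c1ccccc1)(c1ccccc1)c1ccccc1.[Br-] | starting material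
2 | (tert-butyldimethylsilyloxy)acetaldehyde | CC(C)(C)[Si](C)(C)OCC=O | starting material
3 | sodium 5-(triphenyl-λ5-phosphanylidene)pentanoate (ylide) | [Na+].[O-]C(=O)CCCC=P(c1ccccc1)(c1ccccc1)c1ccccc1 | intermediate
4 | (Z)-7-(tert-butyldimethylsilyloxy)hept-5-enoic acid | CC(C)(C)[Si](C)(C)OC/C=C\CCCC(=O)O | intermediate
5 | methyl (Z)-7-(tert-butyldimethylsilyloxy)hept-5-enoate | CC(C)(C)[Si](C)(C)OC/C=C\CCCC(=O)OC | intermediate
6 | methyl (Z)-7-bromohept-5-enoate | BrC/C=C\CCCC(=O)OC | intermediate
7 | (R)-1-(2,4,6-triisopropylphenyl)ethanol | C[C@@H](O)c1c(C(C)C)cc(C(C)C)cc1C(C)C | starting material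
8 | trichloroethylene | ClC=C(Cl)Cl | starting material
9 | potassium (R)-1-(2,4,6-triisopropylphenyl)ethoxide | C[C@@H]([O-])c1c(C(C)C)cc(C(C)C)cc1C(C)C.[K+] | intermediate
10 | dichloroacetylene | ClC#CCl | intermediate
11 | 2-[(R)-1-{[(E)-1,2-dichloroethenyl]oxy}ethyl]-1,3,5-triisopropylbenzene | C[C@@H](O/C(Cl)=C\Cl)c1c(C(C)C)cc(C(C)C)cc1C(C)C | intermediate
12 | 2-[(R)-1-(chloroethynyloxy)ethyl]-1,3,5-triisopropylbenzene | C[C@@H](OC#CCl)c1c(C(C)C)cc(C(C)C)cc1C(C)C | intermediate
13 | lithium 2-[(R)-1-(2,4,6-triisopropylphenyl)ethoxy]ethynide | C[C@@H](OC#C[Li])c1c(C(C)C)cc(C(C)C)cc1C(C)C | intermediate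
14 | methyl (Z)-9-[(R)-1-(2,4,6-triisopropylphenyl)ethoxy]non-5-en-8-ynoate | C[C@@H](OC#CC/C=C\CCCC(=O)OC)c1c(C(C)C)cc(C(C)C)cc1C(C)C | intermediate
15 | methyl (5Z,8Z)-9-[(R)-1-(2,4,6-triisopropylphenyl)ethoxy]nona-5,8-dienoate | C[C@@H](O/C=C\C/C=C\CCCC(=O)OC)c1c(C(C)C)cc(C(C)C)cc1C(C)C | intermediate
16 | trichloroacetyl chloride | ClC(Cl)(Cl)C(Cl)=O | starting material
17 | dichloroketene | ClC(Cl)=C=O | intermediate
18 | methyl (Z)-7-[(1S,2R)-3,3-dichloro-4-oxo-2-{(R)-1-(2,4,6-triisopropylphenyl)ethoxy}cyclobutyl]hept-5-enoate (C8 chain and C9 oxygen cis) | O=C1C(Cl)(Cl)[C@H](O[C@H](C)c2c(C(C)C)cc(C(C)C)cc2C(C)C)[C@@H]1C/C=C\CCCC(=O)OC | intermediate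
19 | methyl (Z)-7-[(1R,2R)-3,3-dichloro-4-oxo-2-{(R)-1-(2,4,6-triisopropylphenyl)ethoxy}cyclopentyl]hept-5-enoate | C1C(=O)C(Cl)(Cl)[C@H](O[C@H](C)c2c(C(C)C)cc(C(C)C)cc2C(C)C)[C@@H]1C/C=C\CCCC(=O)OC | intermediate
20 | methyl (Z)-7-[(1R,5R)-4,4-dichloro-5-{(R)-1-(2,4,6-triisopropylphenyl)ethoxy}-3-(trimethylsilyloxy)cyclopent-2-en-1-yl]hept-5-enoate | C1=C(O[Si](C)(C)C)C(Cl)(Cl)[C@H](O[C@H](C)c2c(C(C)C)cc(C(C)C)cc2C(C)C)[C@@H]1C/C=C\CCCC(=O)OC | intermediate
21 | oct-1-en-3-one | C=CC(=O)CCCCC | starting material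
22 | methyl (Z)-7-[(1R,2R,5R)-4,4-dichloro-3-oxo-2-(3-oxooctyl)-5-{(R)-1-(2,4,6-triisopropylphenyl)ethoxy}cyclopentyl]hept-5-enoate | CCCCCC(=O)CC[C@H]1C(=O)C(Cl)(Cl)[C@H](O[C@H](C)c2c(C(C)C)cc(C(C)C)cc2C(C)C)[C@@H]1C/C=C\CCCC(=O)OC | intermediate
23 | methyl (Z)-7-[4-chloro-3-oxo-2-(3-oxooctyl)-5-{(R)-1-(2,4,6-triisopropylphenyl)ethoxy}cyclopentyl]hept-5-enoate (C8, C9, C12 as in 22; either configuration at C10) | CCCCCC(=O)CC[C@H]1C(=O)C(Cl)[C@H](O[C@H](C)c2c(C(C)C)cc(C(C)C)cc2C(C)C)[C@@H]1C/C=C\CCCC(=O)OC | intermediate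
24 | methyl (Z)-7-[(1R,2R,5S)-3-oxo-2-(3-oxooctyl)-5-{(R)-1-(2,4,6-triisopropylphenyl)ethoxy}cyclopentyl]hept-5-enoate | CCCCCC(=O)CC[C@H]1C(=O)C[C@H](O[C@H](C)c2c(C(C)C)cc(C(C)C)cc2C(C)C)[C@@H]1C/C=C\CCCC(=O)OC | intermediate
25 | methyl (Z)-7-[(1R,2R,5S)-5-hydroxy-3-oxo-2-(3-oxooctyl)cyclopentyl]hept-5-enoate | CCCCCC(=O)CC[C@H]1C(=O)C[C@H](O)[C@@H]1C/C=C\CCCC(=O)OC | intermediate
26 | (Z)-7-[(1R,2R,5S)-5-hydroxy-3-oxo-2-(3-oxooctyl)cyclopentyl]hept-5-enoic acid (13,14-dihydro-15-keto-PGD2) | CCCCCC(=O)CC[C@H]1C(=O)C[C@H](O)[C@@H]1C/C=C\CCCC(=O)O | target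

**Step count and risks**

Total step count: 13. Longest linear sequence: 12 steps (steps 1–3 and 5–13, from 1); step 4 is a one-step branch from 7 that joins at step 5.

Steps most likely to fail:

Step 5. The lithium acetylide may add to the methyl ester of 6 or of the product, or it may deprotonate the C7 methylene and isomerise the skipped enyne, instead of undergoing clean SN2 alkylation. The fallback sets out from dichlorovinyl ether 11. The acetylide would be generated as before but quenched with MeOH, to isolate the terminal alkynyl ether 2-[(R)-1-(ethynyloxy)ethyl]-1,3,5-triisopropylbenzene F1. This would be joined to bromide 6 by the copper-mediated coupling of terminal alkynes with allylic halides (CuI, NaI, Cs2CO3, DMF, rt), in which the ester is inert towards the soft copper acetylide. The route is rejoined at enyne 14.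

Step 10. The Lewis acid may ionise the acid-labile arylethyl ether, or the chlorine-deactivated enol ether may add so slowly that the enone polymerises first. The fallback sets out from cyclopentanone 19 and exchanges the auxiliary for a silyl ether before the C–C bond is made.
- CF3CO2H in CH2Cl2 at 0 °C would remove the auxiliary to give methyl (Z)-7-[(1R,2R)-3,3-dichloro-2-hydroxy-4-oxocyclopentyl]hept-5-enoate F2. This is safe at this stage because C10 bears no hydrogen and water cannot be lost.
- t-BuMe2SiOTf and 2,6-lutidine would give the silyl ether methyl (Z)-7-[(1R,2R)-2-(tert-butyldimethylsilyloxy)-3,3-dichloro-4-oxocyclopentyl]hept-5-enoate F3.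
- Me3SiOTf/Et3N would give its enol ether methyl (Z)-7-[(1R,5R)-5-(tert-butyldimethylsilyloxy)-4,4-dichloro-3-(trimethylsilyloxy)cyclopent-2-en-1-yl]hept-5-enoate F4.
- With no acid-labile ether left, the addition to enone 21 could be forced with stoichiometric TiCl4 at −78 °C to give methyl (Z)-7-[(1R,2R,5R)-5-(tert-butyldimethylsilyloxy)-4,4-dichloro-3-oxo-2-(3-oxooctyl)cyclopentyl]hept-5-enoate F5.
- Bu3SnH/AIBN would take this through the monochloro ketone methyl (Z)-7-[5-(tert-butyldimethylsilyloxy)-4-chloro-3-oxo-2-(3-oxooctyl)cyclopentyl]hept-5-enoate F6 (not isolated) to methyl (Z)-7-[(1R,2R,5S)-5-(tert-butyldimethylsilyloxy)-3-oxo-2-(3-oxooctyl)cyclopentyl]hept-5-enoate F7.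
- Aqueous HF in MeCN at 0 °C would remove the silyl ether, rejoining the route at hydroxy ester 25.

Step 12. Under the acid the freed β-hydroxy ketone may lose water across C9–C10 to the cyclopentenone, or the 1,5-diketone may undergo acid-catalysed aldol cyclisation. The fallback changes the order of the last operations and sets out from dichloro diketone 22. CF3CO2H/CH2Cl2 would remove the auxiliary while C10 still carries two chlorines and no hydrogen, so elimination across C9–C10 is impossible. This gives methyl (Z)-7-[(1R,2R,5R)-4,4-dichloro-5-hydroxy-3-oxo-2-(3-oxooctyl)cyclopentyl]hept-5-enoate F8. Neutral radical dechlorination (Bu3SnH, AIBN, benzene, 80 °C) would then pass through the monochloro ketone methyl (Z)-7-[4-chloro-5-hydroxy-3-oxo-2-(3-oxooctyl)cyclopentyl]hept-5-enoate F9 (not isolated) and rejoin the route at hydroxy ester 25.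

**Further compounds**
F1 | step 5 | 2-[(R)-1-(ethynyloxy)ethyl]-1,3,5-triisopropylbenzene | C[C@@H](OC#C)c1c(C(C)C)cc(C(C)C)cc1C(C)C
F2 | step 10 | methyl (Z)-7-[(1R,2R)-3,3-dichloro-2-hydroxy-4-oxocyclopentyl]hept-5-enoate | C1C(=O)C(Cl)(Cl)[C@H](O)[C@@H]1C/C=C\CCCC(=O)OC
F3 | step 10 | methyl (Z)-7-[(1R,2R)-2-(tert-butyldimethylsilyloxy)-3,3-dichloro-4-oxocyclopentyl]hept-5-enoate | C1C(=O)C(Cl)(Cl)[C@H](O[Si](C)(C)C(C)(C)C)[C@@H]1C/C=C\CCCC(=O)OC
F4 | step 10 | methyl (Z)-7-[(1R,5R)-5-(tert-butyldimethylsilyloxy)-4,4-dichloro-3-(trimethylsilyloxy)cyclopent-2-en-1-yl]hept-5-enoate | C1=C(O[Si](C)(C)C)C(Cl)(Cl)[C@H](O[Si](C)(C)C(C)(C)C)[C@@H]1C/C=C\CCCC(=O)OC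
F5 | step 10 | methyl (Z)-7-[(1R,2R,5R)-5-(tert-butyldimethylsilyloxy)-4,4-dichloro-3-oxo-2-(3-oxooctyl)cyclopentyl]hept-5-enoate | CCCCCC(=O)CC[C@H]1C(=O)C(Cl)(Cl)[C@H](O[Si](C)(C)C(C)(C)C)[C@@H]1C/C=C\CCCC(=O)OC
F6 | step 10 | methyl (Z)-7-[5-(tert-butyldimethylsilyloxy)-4-chloro-3-oxo-2-(3-oxooctyl)cyclopentyl]hept-5-enoate (either configuration at C10) | CCCCCC(=O)CC[C@H]1C(=O)C(Cl)[C@H](O[Si](C)(C)C(C)(C)C)[C@@H]1C/C=C\CCCC(=O)OC
F7 | step 10 | methyl (Z)-7-[(1R,2R,5S)-5-(tert-butyldimethylsilyloxy)-3-oxo-2-(3-oxooctyl)cyclopentyl]hept-5-enoate | CCCCCC(=O)CC[C@H]1C(=O)C[C@H](O[Si](C)(C)C(C)(C)C)[C@@H]1C/C=C\CCCC(=O)OC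
F8 | step 12 | methyl (Z)-7-[(1R,2R,5R)-4,4-dichloro-5-hydroxy-3-oxo-2-(3-oxooctyl)cyclopentyl]hept-5-enoate | CCCCCC(=O)CC[C@H]1C(=O)C(Cl)(Cl)[C@H](O)[C@@H]1C/C=C\CCCC(=O)OC
F9 | step 12 | methyl (Z)-7-[4-chloro-5-hydroxy-3-oxo-2-(3-oxooctyl)cyclopentyl]hept-5-enoate (either configuration at C10) | CCCCCC(=O)CC[C@H]1C(=O)C(Cl)[C@H](O)[C@@H]1C/C=C\CCCC(=O)OC
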